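**Retrosynthetic overview**

1. The γ-lactone is made last, by cutting C2–C3 and O–C4: a one-flask [3+2] annulation of an acetate enolate equivalent (ketene silyl acetal 18) onto monocyclic peroxyacetal 17. The enabling feature is that C3 and C4 of the 1,2-dioxane ring are vicinal latent electrophiles: C3 is a peroxyacetal carbon (peroxycarbenium ion) and C4 carries an exocyclic methylene (tertiary cation on protonation, which also supplies the C4 methyl).
2. 17 comes from open-chain 2-methylene-4-silylperoxy aldehyde 16 by peroxyacetalisation, which closes the 1,2-dioxane; C3 and the methylene carbon come from a Wittig homologation and a Mannich methylenation of aldehyde 13.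
3. The C6 tertiary hydroperoxide comes from invertive H2O2 opening of 2,2-disubstituted oxetane 10, made from methyl ketone 8 by catalytic asymmetric double sulfur-ylide addition; the oxetane supplies C5 and C4.
4. 8 comes from copper-catalysed asymmetric conjugate addition (sets C8) of the Grignard reagent of bromide 5 to pent-3-en-2-one; 5 comes from carboalumination/benzylation of 4-pentyn-1-ol (E-alkene).
5. Ring order: oxetane (temporary, step 4), then 1,2-dioxane (step 10), then γ-lactone (step 11).

Key step: step 11

Remark: atom numbers follow the natural product (C1 lactone carbonyl, C2 its CH2, C3 the CH bearing the peroxide, C4 and C6 the quaternary carbons, C5 the ring CH2, C8 the side-chain CHMe); as an assumption, the sense of induction of the chiral catalysts in steps 3 and 4 is assigned by analogy with simpler substrates, and the mirror-image catalyst is used if a sense proves opposite; in step 11 the catalyst enantiomer is chosen to deliver 19.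

**Route**

Step 1
Reactants: 1 4-pentyn-1-ol; 2 benzyl bromide
Product: 4 (E)-4-methyl-6-phenylhex-4-en-1-ol, via alkenylalane 3 (not isolated)
Conditions: AlMe3 (3 equiv), Cp2ZrCl2 (0.25 equiv), CH2Cl2, 0 °C to rt; then 2, Pd(PPh3)4 (5 mol%), THF, rt
Reagents that add atoms: trimethylaluminium, C[Al](C)C
Why: Zirconium-catalysed syn-methylalumination of the terminal alkyne (Negishi carboalumination) places methyl and aluminium cis, and the palladium-catalysed cross-coupling of the alkenylalane with the benzylic bromide proceeds with retention, so the E-trisubstituted alkene should form as a single isomer.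

Step 2
Reactants: 4 (E)-4-methyl-6-phenylhex-4-en-1-ol
Product: 5 (E)-(6-bromo-3-methylhex-2-en-1-yl)benzene
Conditions: CBr4, PPh3, CH2Cl2, 0 °C
Reagents that add atoms: carbon tetrabromide, BrC(Br)(Br)Br
Why: Appel bromination of the unhindered primary alcohol should proceed cleanly under neutral conditions that leave the trisubstituted alkene untouched.

Step 3
Reactants: 5 (E)-(6-bromo-3-methylhex-2-en-1-yl)benzene; 6 (E)-pent-3-en-2-one
Product: 8 (4S,8E)-4,8-dimethyl-10-phenyldec-8-en-2-one, via Grignard reagent 7 (not isolated)
Conditions: Mg, Et2O, rt; then CuBr·SMe2 (5 mol%), (R)-1-[(S)-2-(diphenylphosphino)ferrocenyl]ethyldicyclohexylphosphine (6 mol%), 6, t-BuOMe, −75 °C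
Reagents that add atoms: none
Why: Copper-catalysed asymmetric conjugate addition of a primary alkyl Grignard reagent to an acyclic methyl enone should set the C8 methyl stereocentre by ligand-controlled facial selection at the enone β-carbon.

Step 4
Reactants: 8 (4S,8E)-4,8-dimethyl-10-phenyldec-8-en-2-one
Product: 10 (2S)-2-methyl-2-[(2S,6E)-2,6-dimethyl-8-phenyloct-6-en-1-yl]oxetane, via epoxide 9 (not isolated)
Conditions: Me3S(O)I, NaH, LaLi3[(S)-binaphthoxide]3 (5 mol%), (2,4,6-(MeO)3C6H2)3P=O (5 mol%), 5 Å MS, THF, rt; then more ylide and LaLi3[(S)-binaphthoxide]3 (to 20 mol%), 45 °C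
Reagents that add atoms: dimethylsulfoxonium methylide, [CH2-][S+](C)(C)=O
Why: Catalytic asymmetric Corey–Chaykovsky epoxidation of the methyl ketone by the lanthanum–lithium binaphthoxide sets C6 through methyl-versus-alkyl face discrimination, and a second ylide equivalent expands the epoxide at its CH2 terminus to the oxetane without touching C6, the faster ring expansion of the major epoxide diastereomer being expected to raise the stereochemical purity.

Step 5
Reactants: 10 (2S)-2-methyl-2-[(2S,6E)-2,6-dimethyl-8-phenyloct-6-en-1-yl]oxetane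
Product: 11 (3R,5S,9E)-3-hydroperoxy-3,5,9-trimethyl-11-phenylundec-9-en-1-ol
Conditions: H2O2 (anhydrous, in Et2O, excess), Me3SiOTf (0.2 equiv), Et2O, −78 to 0 °C
Reagents that add atoms: hydrogen peroxide, OO
Why: Lewis-acid-promoted perhydrolysis of a 2,2-disubstituted oxetane occurs at the tertiary carbon in an SN2-like manner, so the C6 hydroperoxide should form with inversion, the ring strain allowing conditions mild enough for the trisubstituted alkene.

Step 6
Reactants: 11 (3R,5S,9E)-3-hydroperoxy-3,5,9-trimethyl-11-phenylundec-9-en-1-ol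
Product: 12 triethyl{[(3R,5S,9E)-3,5,9-trimethyl-11-phenyl-1-(triethylsilyloxy)undec-9-en-3-yl]peroxy}silane
Conditions: Et3SiCl (2.5 equiv), imidazole, DMF, 0 °C
Reagents that add atoms: chlorotriethylsilane, CC[Si](Cl)(CC)CC
Why: Imidazole-promoted silylation should convert both the alcohol and the hydroperoxide into triethylsilyl derivatives, masking the acidic OOH for the base-mediated steps that follow without affecting C6.

Step 7
Reactants: 12 triethyl{[(3R,5S,9E)-3,5,9-trimethyl-11-phenyl-1-(triethylsilyloxy)undec-9-en-3-yl]peroxy}silane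
Product: 13 (3R,5S,9E)-3,5,9-trimethyl-11-phenyl-3-(triethylsilylperoxy)undec-9-enal
Conditions: (COCl)2, DMSO, CH2Cl2, −78 °C; Et3N, −78 to −30 °C
Reagents that add atoms: none
Why: Under Swern conditions a primary triethylsilyl ether is oxidised directly to the aldehyde (the chlorosulfonium ion attacks the ether oxygen and expels the silyl chloride), whereas the less nucleophilic, hindered oxygen of the tertiary silyl peroxide should remain intact.

Step 8
Reactants: 13 (3R,5S,9E)-3,5,9-trimethyl-11-phenyl-3-(triethylsilylperoxy)undec-9-enal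
Product: 14 (4R,6S,10E)-1-methoxy-4,6,10-trimethyl-12-phenyl-4-(triethylsilylperoxy)dodeca-1,10-diene (1E/1Z mixture)
Conditions: MeOCH2PPh3Cl, KN(SiMe3)2, THF, −78 to 0 °C
Reagents that add atoms: (methoxymethylene)triphenylphosphorane, COC=P(c1ccccc1)(c1ccccc1)c1ccccc1
Why: Wittig olefination with the methoxymethylene ylide adds the carbon that becomes C3 as an enol ether (one-carbon homologation), the enol ether geometry being irrelevant to what follows.

Step 9
Reactants: 14 (4R,6S,10E)-1-methoxy-4,6,10-trimethyl-12-phenyl-4-(triethylsilylperoxy)dodeca-1,10-diene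
Product: 16 (4R,6S,10E)-4,6,10-trimethyl-2-methylidene-12-phenyl-4-(triethylsilylperoxy)dodec-10-enal, via Mannich base 15 (not isolated)
Conditions: CH2=NMe2+ I−, CH2Cl2, rt; aq. NaHCO3; then Et3N, CH2Cl2, rt
Reagents that add atoms: N,N-dimethylmethyleneiminium iodide, C=[N+](C)C.[I-]; water, O
Why: Mannich reaction of the nucleophilic enol ether β-carbon with the preformed iminium salt and hydrolysis should give the β-amino aldehyde, whose base-induced loss of dimethylamine (α-methylenation) installs the methylene that becomes the C4 methyl group.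

Step 10
Reactants: 16 (4R,6S,10E)-4,6,10-trimethyl-2-methylidene-12-phenyl-4-(triethylsilylperoxy)dodec-10-enal
Product: 17 (6R)-3-methoxy-6-methyl-4-methylidene-6-[(2S,6E)-2,6-dimethyl-8-phenyloct-6-en-1-yl]-1,2-dioxane (both C3 anomers)
Conditions: HCl (cat.), MeOH, 0 °C to rt
Reagents that add atoms: methanol, CO
Why: Acidic methanolysis should remove the silyl group from the peroxide and the liberated hydroperoxide should add to the aldehyde in a 6-exo-trig peroxyacetalisation fixed as the mixed methyl peroxyacetal, the C3 configuration being inconsequential because C3 is ionised in the next step.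

Step 11
Reactants: 17 (6R)-3-methoxy-6-methyl-4-methylidene-6-[(2S,6E)-2,6-dimethyl-8-phenyloct-6-en-1-yl]-1,2-dioxane; 18 1-tert-butoxy-1-(tert-butyldimethylsilyloxy)ethene
Product: 20 plakortolide G, via tert-butyl ester 19 (not isolated)
Conditions: 18 (1.1 equiv), chiral imidodiphosphorimidate acid HN[P(=NSO2CF3)(O2C20H10Ar2)]2 (O2C20H10Ar2 = 3,3′-diaryl-1,1′-binaphthalene-2,2′-diolate, Ar = 3,5-(CF3)2C6H3; 5 mol%) of the sense that gives 19, toluene, −78 °C; then Tf2NH (20 mol%), −78 to 0 °C
Reagents that add atoms: none
Why: Proposed new method: the in situ silylated chiral acid ionises the peroxyacetal to a cyclic peroxycarbenium ion paired with the confined chiral anion, the silyl ketene acetal attacks C3 to form the C2–C3 bond, and the Brønsted acid then protonates the exocyclic 1,1-disubstituted alkene to a tertiary C4 cation that is captured by the ester carbonyl with loss of isobutene to form the O–C4 bond, so that the γ-lactone is annulated in one flask as a formal [3+2] addition of an acetate enolate equivalent across C3/C4. The closest known reaction types are the Lewis-acid-mediated addition of silyl ketene acetals to 3-alkoxy-1,2-dioxolanes and 1,2-dioxanes through peroxycarbenium ions, the imidodiphosphorimidate-catalysed asymmetric addition of silyl nucleophiles to cyclic oxocarbenium ions, and the acid-catalysed hydrolactonisation of 4-methylene alkanoic acids and esters. The lactone ring closes in a 5-exo-trig Markovnikov mode, the carbonyl oxygen adding to the cation derived from the exocyclic alkene. C3 is set by catalyst control, the chiral counter-anion shielding one face of the nearly planar cation (the substrate has almost no facial bias of its own because C6 carries two groups of similar size), and C4 is set by the substrate, since the two-atom tether on C3 can only reach the cis face and gives the cis-fused bicycle. The step needs attack at C3 and not at the exocyclic CH2 terminus, which the oxygen-stabilised charge at C3 should secure, and protonation of the ring methylene in preference to the side-chain alkene, which the intramolecular capture by the ester (made irreversible by loss of isobutene) and the low temperature should secure; the peroxide bond is expected to survive as it does under related silyl triflate conditions.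

**Compound list**

1 | 4-pentyn-1-ol | C#CCCCO | starting material
2 | benzyl bromide | BrCc1ccccc1 | starting material
3 | alkenylalane: O-dimethylaluminium alkoxide of (E)-5-(dimethylalumanyl)-4-methylpent-4-en-1-ol | C[Al](C)OCCC/C(C)=C/[Al](C)C | intermediate
4 | (E)-4-methyl-6-phenylhex-4-en-1-ol | OCCC/C(C)=C/Cc1ccccc1 | intermediate
5 | (E)-(6-bromo-3-methylhex-2-en-1-yl)benzene | BrCCC/C(C)=C/Cc1ccccc1 | intermediate
6 | (E)-pent-3-en-2-one | C/C=C/C(C)=O | starting material
7 | [(E)-4-methyl-6-phenylhex-4-en-1-yl]magnesium bromide | Br[Mg]CCC/C(C)=C/Cc1ccccc1 | intermediate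
8 | (4S,8E)-4,8-dimethyl-10-phenyldec-8-en-2-one | C/C(=C\Cc1ccccc1)CCC[C@H](C)CC(C)=O | intermediate
9 | (2S)-2-methyl-2-[(2S,6E)-2,6-dimethyl-8-phenyloct-6-en-1-yl]oxirane | C/C(=C\Cc1ccccc1)CCC[C@H](C)C[C@@]1(C)CO1 | intermediate
10 | (2S)-2-methyl-2-[(2S,6E)-2,6-dimethyl-8-phenyloct-6-en-1-yl]oxetane | C/C(=C\Cc1ccccc1)CCC[C@H](C)C[C@@]1(C)CCO1 | intermediate
11 | (3R,5S,9E)-3-hydroperoxy-3,5,9-trimethyl-11-phenylundec-9-en-1-ol | C/C(=C\Cc1ccccc1)CCC[C@H](C)C[C@@](C)(OO)CCO | intermediate
12 | triethyl{[(3R,5S,9E)-3,5,9-trimethyl-11-phenyl-1-(triethylsilyloxy)undec-9-en-3-yl]peroxy}silane | C/C(=C\Cc1ccccc1)CCC[C@H](C)C[C@@](C)(OO[Si](CC)(CC)CC)CCO[Si](CC)(CC)CC | intermediate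
13 | (3R,5S,9E)-3,5,9-trimethyl-11-phenyl-3-(triethylsilylperoxy)undec-9-enal | C/C(=C\Cc1ccccc1)CCC[C@H](C)C[C@@](C)(OO[Si](CC)(CC)CC)CC=O | intermediate
14 | (4R,6S,10E)-1-methoxy-4,6,10-trimethyl-12-phenyl-4-(triethylsilylperoxy)dodeca-1,10-diene (1E/1Z mixture) | C/C(=C\Cc1ccccc1)CCC[C@H](C)C[C@@](C)(OO[Si](CC)(CC)CC)CC=COC | intermediate
15 | Mannich base: (4R,6S,10E)-2-[(dimethylamino)methyl]-4,6,10-trimethyl-12-phenyl-4-(triethylsilylperoxy)dodec-10-enal (C2 epimers) | C/C(=C\Cc1ccccc1)CCC[C@H](C)C[C@@](C)(OO[Si](CC)(CC)CC)CC(CN(C)C)C=O | intermediate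
16 | (4R,6S,10E)-4,6,10-trimethyl-2-methylidene-12-phenyl-4-(triethylsilylperoxy)dodec-10-enal | C/C(=C\Cc1ccccc1)CCC[C@H](C)C[C@@](C)(OO[Si](CC)(CC)CC)CC(=C)C=O | intermediate
17 | (6R)-3-methoxy-6-methyl-4-methylidene-6-[(2S,6E)-2,6-dimethyl-8-phenyloct-6-en-1-yl]-1,2-dioxane (both C3 anomers) | C/C(=C\Cc1ccccc1)CCC[C@H](C)C[C@]1(C)CC(=C)C(OC)OO1 | intermediate
18 | 1-tert-butoxy-1-(tert-butyldimethylsilyloxy)ethene (silyl ketene acetal of tert-butyl acetate) | C=C(OC(C)(C)C)O[Si](C)(C)C(C)(C)C | starting material
19 | tert-butyl 2-{(3R,6R)-6-methyl-4-methylidene-6-[(2S,6E)-2,6-dimethyl-8-phenyloct-6-en-1-yl]-1,2-dioxan-3-yl}acetate | C/C(=C\Cc1ccccc1)CCC[C@H](C)C[C@]1(C)CC(=C)[C@@H](CC(=O)OC(C)(C)C)OO1 | intermediate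
20 | plakortolide G: cis-fused 1,2-dioxane/γ-lactone with 3R,4R,6R,8S configuration and the 12E side-chain alkene | C/C(=C\Cc1ccccc1)CCC[C@H](C)C[C@]1(C)C[C@@]2(C)OC(=O)C[C@H]2OO1 | target

**Step count and risks**

Total step count: 11. Longest linear sequence: 11 steps (from 4-pentyn-1-ol 1).

Steps most likely to fail:

1. Step 11 (Proposed new method). The chiral anion may discriminate the faces of the peroxycarbenium ion poorly, the nucleophile may attack the exocyclic terminus, or the acid of the lactonisation stage may isomerise the side-chain alkene or cleave the O–O bond. The fallback uses known chemistry, sets out from 17 and returns at 20. Me3SiOTf-promoted addition of 18 to 17 (CH2Cl2, −78 °C) should give ester 19, which is isolated here by chromatography from its C3 epimer if that forms. Iodolactonisation of 19 (I2, NaHCO3, MeCN, 0 °C), in which the ester oxygen opens the iodonium ion of the ring methylene at C4 with loss of the tert-butyl group, should give iodomethyl lactone F1 under non-acidic conditions that spare the side-chain alkene. Radical deiodination (Bu3SnH, Et3B, air, toluene, 0 °C) then gives 20.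

2. Step 5. The oxetane opening may take on partial SN1 character and erode the C6 configuration, water may compete to give the 1,3-diol, or the acidic peroxide medium may attack the trisubstituted alkene. The fallback sets out from 8 and returns at 16, forming the C6–O–O unit by peroxycarbenium allylation instead of ring opening. Ketone 8 is converted (HC(OMe)3, MeOH, anhydrous H2O2, cat. TsOH) to α-methoxy hydroperoxide F2 and silylated (Et3SiCl, imidazole) to triethylsilyl peroxyketal F3. Hosomi–Sakurai-type allylation (allyltrimethylsilane, SnCl4, CH2Cl2, −78 °C) gives homoallyl silyl peroxide F4. Hydroboration–oxidation of the terminal alkene (9-borabicyclo[3.3.1]nonane, THF; NaBO3) gives alcohol F5, and Dess–Martin periodinane (NaHCO3, CH2Cl2) gives aldehyde F6. α-Methylenation (aq. HCHO, pyrrolidine, EtCO2H, i-PrOH, 45 °C) then gives 16. This fallback forms C6 without control, so 16 arrives with its C6 epimer and the epimers are separated after ring closure (at 17 or at 20).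

3. Step 7. The β-silylperoxy aldehyde may lose the peroxide by base-induced β-elimination during the Swern oxidation or the following Wittig step, or the peroxide silyl group may be cleaved. The fallback sets out from 11 and returns at 14, carrying the aldehyde as a cyclic peroxyhemiacetal instead of protecting the hydroperoxide. Oxidation of 11 with 2,2,6,6-tetramethylpiperidin-1-oxyl (cat.) and PhI(OAc)2 in CH2Cl2 should give, after ring closure of the hydroperoxy aldehyde, 1,2-dioxolan-3-ol F7, in which the peroxide is part of a ring and cannot be expelled. F7 is opened only in the Wittig step (MeOCH2PPh3Cl, KN(SiMe3)2, 3 equiv, THF, −78 to 0 °C), where the peroxide is present as its anion, and the hydroperoxide anion is silylated in the same flask (Et3SiCl) to give 14.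

**Further compounds**

F1 | step 11 | iodomethyl lactone: 20 with CH2I in place of the C4 methyl group, same spatial arrangement at all centres | C/C(=C\Cc1ccccc1)CCC[C@H](C)C[C@]1(C)C[C@@]2(CI)OC(=O)C[C@H]2OO1
F2 | step 5 | (4S,8E)-2-hydroperoxy-2-methoxy-4,8-dimethyl-10-phenyldec-8-ene (C2 epimers) | C/C(=C\Cc1ccccc1)CCC[C@H](C)CC(C)(OC)OO
F3 | step 5 | triethyl{[(4S,8E)-2-methoxy-4,8-dimethyl-10-phenyldec-8-en-2-yl]peroxy}silane (C2 epimers) | C/C(=C\Cc1ccccc1)CCC[C@H](C)CC(C)(OC)OO[Si](CC)(CC)CC
F4 | step 5 | triethyl{[(6S,10E)-4,6,10-trimethyl-12-phenyldodeca-1,10-dien-4-yl]peroxy}silane (C4 epimers) | C/C(=C\Cc1ccccc1)CCC[C@H](C)CC(C)(CC=C)OO[Si](CC)(CC)CC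
F5 | step 5 | (6S,10E)-4,6,10-trimethyl-12-phenyl-4-(triethylsilylperoxy)dodec-10-en-1-ol (C4 epimers) | C/C(=C\Cc1ccccc1)CCC[C@H](C)CC(C)(CCCO)OO[Si](CC)(CC)CC
F6 | step 5 | (6S,10E)-4,6,10-trimethyl-12-phenyl-4-(triethylsilylperoxy)dodec-10-enal (C4 epimers) | C/C(=C\Cc1ccccc1)CCC[C@H](C)CC(C)(CCC=O)OO[Si](CC)(CC)CC
F7 | step 7 | (5R)-5-methyl-5-[(2S,6E)-2,6-dimethyl-8-phenyloct-6-en-1-yl]-1,2-dioxolan-3-ol (C3 anomers) | C/C(=C\Cc1ccccc1)CCC[C@H](C)C[C@]1(C)CC(O)OO1
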